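The data were computed from invented constants; scatter was added.

A leftover in the balance carries this flask: complex with one exchanged stands in none of the tables of readings, and the share asked about does not count it.

| flask | starting complex | incoming ligand | leaving ligand | temperature | remark | time |
|---|---|---|---|---|---|---|
| south-east | 0.50 M (fed, over 80 min) | 1 equiv | 0.50 equiv | −28 °C | run made earlier; the fed solution adds 0.50 times the starting volume |  |
| north-west | 0.50 M (fed, over 80 min) | 4 equiv | 0.50 equiv | 0 °C | run made earlier; the fed solution adds 0.50 times the starting volume |  |
| zeta | 0.50 M (fed, over 25 min) | 2.00 equiv | 0.500 equiv |  | at 10 °C throughout; the fed solution adds 0.50 times the starting volume | 80 min |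
| epsilon | 0.50 M (fed, over 80 min) | 2.00 equiv | 0.500 equiv |  | at −40 °C until 40 min, from then on at 10 °C; the fed solution adds 0.50 times the starting volume | 80 min |

| run | time / min | complex with two exchanged / % | side product / % | starting complex / % |
|---|---|---|---|---|
| south-east | 3.00 | 0.3 | 1.2 | 3.3 |
| south-east | 6.00 | 0.7 | 1.4 | 6.1 |
| south-east | 12.0 | 0.3 | 3.7 | 8.5 |
| south-east | 15.0 | 0.8 | 6.1 | 11.1 |
| south-east | 30.0 | 2.2 | 16.8 | 14.2 |
| north-west | 0.833 | 0.6 | 0 | 0 |
| north-west | 2.00 | 0.5 | 0.3 | 0.5 |
| north-west | 4.00 | 2.4 | 1.8 | 0.3 |
| north-west | 6.00 | 3.1 | 3.1 | 0.5 |
| north-west | 8.00 | 3.7 | 3.8 | 0 |

(each reading ± 0.5 percentage points)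

- which one finishes higher in share of complex with two exchanged in all that became complex with two exchanged or side product ("neither" within 2 percentage points) (zeta / epsilon / neither)
- share of complex with two exchanged in all that became complex with two exchanged or side product, zeta
- share of complex with two exchanged in all that became complex with two exchanged or side product, epsilon

- amounts and yields of complex with two exchanged count idle adduct too
- charges are per starting volume, the dose included; the dosed solution carries all of it
- steps that have been proposed: starting complex + incoming ligand <-> leaving ligand + complex with one exchanged; complex with one exchanged + incoming ligand <-> leaving ligand + complex with two exchanged; complex with two exchanged + incoming ligand <-> idle adduct; leaving ligand + starting complex -> side product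
- percentages count the whole charge, also what has not yet gone in

What is left over in the north-west run at 8.00 min? The steady feed has brought in 10.0% of the charge. The readings give 3.8% side product, 0% starting complex and 3.7% complex with two exchanged, which leaves 2.50%. I take that as complex with one exchanged.

What is it good for? The second exchange is proposed as reversible, so I define the standing ratio: c(complex with two exchanged)/c(complex with one exchanged) times c(leaving ligand)/c(incoming ligand), read here with the charged ligands and on the assumption that this step stands at equilibrium, 0.185.

How firm is it? It rests on 3 readings of scatter 0.5 percentage points, and at 0 °C, not 10 °C, so it is a rough value.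

And the side product? In the same north-west reading, side product over the rest of what reacted, divided by the charged ligand ratio, gives as a reading a selectivity factor of 4.90.

What do the two give for zeta? At the charged ratio c(leaving ligand)/c(incoming ligand) of 0.250, side product takes 55.1%. The standing ratio puts 19.1% in complex with two exchanged, so the share is 25.8%.

But that ratio moves. My balance of these two amounts puts its end at 0.434, so my mean is 0.342. With that mean, side product takes 62.6%, complex with two exchanged 13.1%, and the share is 17.3%. That end ratio was reckoned with 55.1% side product, less than the 62.6% just found, so I commit to the middle, 21.5%. Epsilon has the same charges and ends at 10 °C, and this reckoning holds no time, so it gives the same number for epsilon.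

The forecast says neither, with 41% (32% to 50%) for zeta and 40% (30% to 50%) for epsilon, on the ground that “All intermediate converts by 80 min”.

The flask gives 16.8% for zeta and 17.1% for epsilon, so neither.

    starting complex + incoming ligand ⇌ leaving ligand + complex with one exchanged (K = 0.590, k = 3.40 × 10⁻⁴ /M/s, Ea = 48.0 kJ/mol, ΔH = 33.0 kJ/mol)
    complex with one exchanged + incoming ligand ⇌ leaving ligand + complex with two exchanged (K = 0.520, k = 4.50 × 10⁻⁴ /M/s, Ea = 64.0 kJ/mol, ΔH = −15.0 kJ/mol)
    complex with two exchanged + incoming ligand ⇌ idle adduct, settled at all times (K = 0.510 /M, ΔH = −22.0 kJ/mol)
    leaving ligand + starting complex → side product (k = 0.00130 /M/s, Ea = 51.0 kJ/mol)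
    (constants at −40 °C)

At 80.0 min zeta still holds 16.4% complex with one exchanged beside 14.0% complex with two exchanged, idle adduct counted. The standing ratio, with that moment's ligands, gives 1.15 for two exchanged over one exchanged; the flask stands at 0.854.

In a second flask, like zeta but with 2.00 equiv of leaving ligand, the end ligands make the standing ratio give 0.348 for complex with two exchanged over complex with one exchanged. At 80.0 min the computed flask has 0.450% complex with two exchanged against 1.72% complex with one exchanged, a ratio of 0.262, and a share of 0.458%.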